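## Retrosynthetic overview
1. The 5α‑OH and 4(15)‑methylene come from an α‑face singlet‑oxygen ene reaction on a Δ4‑3β‑angelate. The 3β‑oxygen comes from Luche reduction and angeloylation of a 4‑en‑3‑one.
2. The 8β‑OAc and methyl acrylate come from opening (KOH, MeI, Ac2O) a cis 8β,12‑α‑methylene lactone. That lactone comes from iodolactonisation and deiodination of a Δ8‑12‑acid, itself made by allylic oxidation of an isopropenyl group.
3. The Δ8 alkene comes from a C9 ketone (enol triflate, then Pd/formate). The 4‑en‑3‑one comes from dehydrogenation of a cis‑fused 3‑decalone.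
4. Key disconnection: C1–C10 and C4–C5 are made by a Diels–Alder reaction of (S)‑carvone with (Z)‑3‑silyloxypenta‑1,3‑diene.
5. Ring order: ring B is bought (carvone, C7). Ring A is made by [4+2]. The lactone ring is only a temporary device that puts oxygen on C8.

Assumption: eudesmane numbering (C1–C15) is used in all names. The C4 configuration of 4–8 (drawn 4α‑methyl, endo adduct) does not matter, because C4 becomes sp2 in step 5.

## Route

Step 1
Reactants: 1 ethyl vinyl ketone (pent‑1‑en‑3‑one)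
Product: 2 (Z)‑3‑(tert‑butyldimethylsilyloxy)penta‑1,3‑diene
Conditions: TBSOTf (1.05 equiv), Et3N (1.5 equiv), Et2O, 0 °C
Reagents that add atoms: tert‑butyldimethylsilyl triflate, CC(C)(C)[Si](C)(C)OS(=O)(=O)C(F)(F)F
Why: Soft enolisation and O‑silylation of the ethyl ketone gives the 2‑silyloxydiene mainly as the Z enol ether, whose methyl group lies "outside" in the s‑cis diene and is therefore the cycloaddition‑competent isomer.

Step 2
Reactants: 2 (Z)‑3‑(tert‑butyldimethylsilyloxy)penta‑1,3‑diene (1.5 equiv); 3 (S)‑(+)‑carvone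
Product: 4 3‑(tert‑butyldimethylsilyloxy)‑5βH‑eudesma‑2,11‑dien‑9‑one (cis‑decalin; 4α‑Me, 5β‑H, 7β‑isopropenyl, 10β‑Me)
Conditions: EtAlCl2 (0.5 equiv), toluene, −20 °C → rt; Et3N/aq. NaHCO3 quench
Reagents that add atoms: none
Why: In this Lewis‑acid‑catalysed Diels–Alder reaction the nucleophilic methyl‑bearing diene terminus bonds to the enone β‑carbon ("para" rule for 2‑silyloxydienes) and the diene adds endo to the face anti to the isopropenyl group, so the bought C7 centre sets C10 (β‑Me) and C5 (β‑H).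

Step 3
Reactants: 4 3‑(tert‑butyldimethylsilyloxy)‑5βH‑eudesma‑2,11‑dien‑9‑one
Product: 6 3‑(tert‑butyldimethylsilyloxy)‑9‑(trifluoromethylsulfonyloxy)‑5βH‑eudesma‑2,8,11‑triene, via potassium Δ8‑enolate of 4 5 (not isolated)
Conditions: KHMDS (1.2 equiv), THF, −78 °C; PhNTf2 (1.3 equiv), −78 → 0 °C
Reagents that add atoms: N‑phenylbis(trifluoromethanesulfonimide), O=S(=O)(N(c1ccccc1)S(=O)(=O)C(F)(F)F)C(F)(F)F
Why: C10 is quaternary, so the C9 ketone can enolise only toward C8 and is trapped on oxygen (enol triflate formation), while C3 stays masked as the silyl enol ether delivered by the cycloaddition.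

Step 4
Reactants: 6 3‑(tert‑butyldimethylsilyloxy)‑9‑(trifluoromethylsulfonyloxy)‑5βH‑eudesma‑2,8,11‑triene
Product: 8 5βH‑eudesma‑8,11‑dien‑3‑one, via 3‑(tert‑butyldimethylsilyloxy)‑5βH‑eudesma‑2,8,11‑triene 7 (not isolated)
Conditions: Pd(OAc)2 (5 mol %), PPh3 (10 mol %), HCO2H (2 equiv), Et3N (3 equiv), DMF, 60 °C; then 1 M HCl, THF, rt
Reagents that add atoms: none
Why: Pd‑catalysed formate hydrogenolysis of the vinyl triflate (Cacchi reduction) turns the C9 carbonyl into the Δ8 alkene without touching the isolated alkenes, and mild acid then hydrolyses the silyl enol ether to the 3‑ketone.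

Step 5
Reactants: 8 5βH‑eudesma‑8,11‑dien‑3‑one
Product: 9 eudesma‑4,8,11‑trien‑3‑one (7β‑isopropenyl, 10β‑Me)
Conditions: IBX (1.5 equiv), 4‑methoxypyridine N‑oxide (1.5 equiv), DMSO, rt
Reagents that add atoms: none
Why: IBX dehydrogenation follows the preferred enol, and an A/B‑cis 3‑ketone carrying a 4‑methyl group enolises toward C4 (as 5β‑3‑keto steroids do), which gives the tetrasubstituted Δ4‑enone and erases the provisional C4 and C5 centres.

Step 6
Reactants: 9 eudesma‑4,8,11‑trien‑3‑one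
Product: 11 3‑oxoeudesma‑4,8,11(13)‑trien‑12‑al, via 12‑hydroxyeudesma‑4,8,11(13)‑trien‑3‑one 10 (not isolated)
Conditions: SeO2 (0.3 equiv), t‑BuOOH (2.5 equiv), CH2Cl2, 0 °C → rt; filter; MnO2 (10 equiv), CH2Cl2, rt
Reagents that add atoms: tert‑butyl hydroperoxide, CC(C)(C)OO (source of the new O, relayed through selenium dioxide, O=[Se]=O)
Why: In this Sharpless–Umbreit allylic oxidation (ene reaction, then [2,3]‑shift) selenium attacks the most nucleophilic 1,1‑disubstituted alkene and oxidises its always‑aligned methyl C–H, and MnO2 then converts the alcohol/aldehyde mixture into the enal.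

Step 7
Reactants: 11 3‑oxoeudesma‑4,8,11(13)‑trien‑12‑al
Product: 12 3‑oxoeudesma‑4,8,11(13)‑trien‑12‑oic acid
Conditions: NaClO2, NaH2PO4, 2‑methyl‑2‑butene (20 equiv), t‑BuOH/H2O, 0 °C → rt
Reagents that add atoms: sodium chlorite, [Na+].[O-]Cl=O
Why: Pinnick oxidation converts the enal into the acrylic acid chemoselectively, because the excess scavenger removes HOCl before it can reach the Δ8 alkene.

Step 8
Reactants: 12 3‑oxoeudesma‑4,8,11(13)‑trien‑12‑oic acid
Product: 13 9α‑iodo‑3‑oxoeudesma‑4,11(13)‑dien‑8β,12‑olide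
Conditions: I2 (2 equiv), NaHCO3 (3 equiv), MeCN/H2O, 0 °C, dark
Reagents that add atoms: iodine, II
Why: In this iodolactonisation Δ8 is the only electron‑rich alkene, the iodonium forms on the α‑face away from the 10β‑methyl, and the 7β‑carboxylate opens it 5‑exo at C8 from the β‑face (trans‑diaxial), which sets 8β‑O and 9α‑I.

Step 9
Reactants: 13 9α‑iodo‑3‑oxoeudesma‑4,11(13)‑dien‑8β,12‑olide
Product: 14 3‑oxoeudesma‑4,11(13)‑dien‑8β,12‑olide
Conditions: Bu3SnH (1.2 equiv, 0.2 M), Et3B (0.2 equiv)/air, toluene, 0 °C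
Reagents that add atoms: none
Why: In this radical chain hydrodeiodination, iodine abstraction by Bu3Sn• is far faster than stannyl addition to the acrylate, and the hindered neopentyl‑type C9 radical is quenched by concentrated tin hydride before it can add intermolecularly, so C8 is unaffected.

Step 10
Reactants: 14 3‑oxoeudesma‑4,11(13)‑dien‑8β,12‑olide
Product: 17 methyl 8β‑acetoxy‑3‑oxoeudesma‑4,11(13)‑dien‑12‑oate, via potassium 8β‑hydroxy‑3‑oxoeudesma‑4,11(13)‑dien‑12‑oate 15 (not isolated), via methyl 8β‑hydroxy‑3‑oxoeudesma‑4,11(13)‑dien‑12‑oate 16 (not isolated)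
Conditions: KOH (1.05 equiv), THF/H2O, 0 °C; evaporate, toluene azeotrope; MeI (3 equiv), DMF, rt; strip excess MeI; Ac2O, DMAP, pyridine, rt
Reagents that add atoms: potassium hydroxide, [K+].[OH-]; iodomethane, CI; acetic anhydride, CC(=O)OC(C)=O
Why: Saponification by acyl–O cleavage keeps the C8 configuration and gives a Michael‑inert acrylate salt, neutral SN2 O‑methylation gives a γ‑hydroxy‑α‑methylene ester of the type that needs acid or strong base to relactonise, and DMAP‑catalysed acetylation then caps the axial 8β‑OH.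

Step 11
Reactants: 17 methyl 8β‑acetoxy‑3‑oxoeudesma‑4,11(13)‑dien‑12‑oate
Product: 18 methyl 8β‑acetoxy‑3β‑hydroxyeudesma‑4,11(13)‑dien‑12‑oate
Conditions: NaBH4 (1.0 equiv), CeCl3·7H2O (1.1 equiv), MeOH, −78 → −40 °C
Reagents that add atoms: none
Why: Luche reduction gives clean 1,2‑reduction of the enone at a temperature where the acrylate and acetate are inert, with axial hydride delivery from the α‑face (anti to the 10β‑methyl) setting the equatorial 3β‑OH.

Step 12
Reactants: 18 methyl 8β‑acetoxy‑3β‑hydroxyeudesma‑4,11(13)‑dien‑12‑oate; 19 angelic acid ((Z)‑2‑methylbut‑2‑enoic acid)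
Product: 21 methyl 8β‑acetoxy‑3β‑angeloyloxyeudesma‑4,11(13)‑dien‑12‑oate, via angelic 2,4,6‑trichlorobenzoic anhydride 20 (not isolated)
Conditions: 19 (3 equiv), 2,4,6‑trichlorobenzoyl chloride (3 equiv), Et3N (6 equiv), toluene, rt; then 18, 80 °C (no DMAP)
Reagents that add atoms: angelic acid 19, C/C=C(/C)C(=O)O
Why: In this Yamaguchi mixed‑anhydride esterification the alcohol attacks the less hindered angeloyl carbonyl, leaving out a nucleophilic catalyst avoids Z→E (tiglate) isomerisation, and O‑acylation leaves C3 untouched.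

Step 13
Reactants: 21 methyl 8β‑acetoxy‑3β‑angeloyloxyeudesma‑4,11(13)‑dien‑12‑oate
Product: 23 methyl 8β‑acetoxy‑3β‑angeloyloxy‑5α‑hydroxyeudesma‑4(15),11(13)‑dien‑12‑oate (CNP0179024.1), via methyl 8β‑acetoxy‑3β‑angeloyloxy‑5α‑hydroperoxyeudesma‑4(15),11(13)‑dien‑12‑oate 22 (not isolated)
Conditions: O2, tetraphenylporphyrin (1 mol %), visible light, CH2Cl2, −10 °C; then PPh3 (1.1 equiv), 0 °C
Reagents that add atoms: oxygen, O=O
Why: In this Schenck ene reaction singlet oxygen attacks only the tetrasubstituted Δ4 alkene (the conjugated esters are far slower) from the α‑face opposite the 10β‑methyl, where the C15 methyl offers the only well‑aligned and electronically favourable allylic H, giving the 5α‑OOH and 4(15)‑ene, which PPh3 reduces with retention.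

## Compound list
1 | ethyl vinyl ketone | C=CC(=O)CC | starting material
2 | (Z)‑3‑(tert‑butyldimethylsilyloxy)penta‑1,3‑diene | C/C=C(/C=C)O[Si](C)(C)C(C)(C)C | intermediate
3 | (S)‑(+)‑carvone | C=C(C)[C@H]1CC=C(C)C(=O)C1 | starting material
4 | 3‑(TBSO)‑5βH‑eudesma‑2,11‑dien‑9‑one | C=C(C)[C@H]1C[C@@H]2[C@H](C)C(O[Si](C)(C)C(C)(C)C)=CC[C@]2(C)C(=O)C1 | intermediate
5 | potassium Δ8‑enolate of 4 | C=C(C)[C@H]1C[C@@H]2[C@H](C)C(O[Si](C)(C)C(C)(C)C)=CC[C@]2(C)C([O-])=C1.[K+] | intermediate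
6 | 3‑(TBSO)‑9‑(triflyloxy)‑5βH‑eudesma‑2,8,11‑triene | C=C(C)[C@H]1C[C@@H]2[C@H](C)C(O[Si](C)(C)C(C)(C)C)=CC[C@]2(C)C(OS(=O)(=O)C(F)(F)F)=C1 | intermediate
7 | 3‑(TBSO)‑5βH‑eudesma‑2,8,11‑triene | C=C(C)[C@H]1C[C@@H]2[C@H](C)C(O[Si](C)(C)C(C)(C)C)=CC[C@]2(C)C=C1 | intermediate
8 | 5βH‑eudesma‑8,11‑dien‑3‑one | C=C(C)[C@H]1C[C@@H]2[C@H](C)C(=O)CC[C@]2(C)C=C1 | intermediate
9 | eudesma‑4,8,11‑trien‑3‑one | C=C(C)[C@H]1CC2=C(C)C(=O)CC[C@]2(C)C=C1 | intermediate
10 | 12‑hydroxyeudesma‑4,8,11(13)‑trien‑3‑one | C=C(CO)[C@H]1CC2=C(C)C(=O)CC[C@]2(C)C=C1 | intermediate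
11 | 3‑oxoeudesma‑4,8,11(13)‑trien‑12‑al | C=C(C=O)[C@H]1CC2=C(C)C(=O)CC[C@]2(C)C=C1 | intermediate
12 | 3‑oxoeudesma‑4,8,11(13)‑trien‑12‑oic acid | C=C(C(=O)O)[C@H]1CC2=C(C)C(=O)CC[C@]2(C)C=C1 | intermediate
13 | 9α‑iodo‑3‑oxoeudesma‑4,11(13)‑dien‑8β,12‑olide | C=C1C(=O)O[C@@H]2[C@@H](I)[C@@]3(C)CCC(=O)C(C)=C3C[C@H]12 | intermediate
14 | 3‑oxoeudesma‑4,11(13)‑dien‑8β,12‑olide | C=C1C(=O)O[C@@H]2C[C@@]3(C)CCC(=O)C(C)=C3C[C@H]12 | intermediate
15 | potassium 8β‑hydroxy‑3‑oxoeudesma‑4,11(13)‑dien‑12‑oate | [K+].C=C(C(=O)[O-])[C@H]1CC2=C(C)C(=O)CC[C@]2(C)C[C@H]1O | intermediate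
16 | methyl 8β‑hydroxy‑3‑oxoeudesma‑4,11(13)‑dien‑12‑oate | C=C(C(=O)OC)[C@H]1CC2=C(C)C(=O)CC[C@]2(C)C[C@H]1O | intermediate
17 | methyl 8β‑acetoxy‑3‑oxoeudesma‑4,11(13)‑dien‑12‑oate | C=C(C(=O)OC)[C@H]1CC2=C(C)C(=O)CC[C@]2(C)C[C@H]1OC(C)=O | intermediate
18 | methyl 8β‑acetoxy‑3β‑hydroxyeudesma‑4,11(13)‑dien‑12‑oate | C=C(C(=O)OC)[C@H]1CC2=C(C)[C@@H](O)CC[C@]2(C)C[C@H]1OC(C)=O | intermediate
19 | angelic acid | C/C=C(/C)C(=O)O | starting material
20 | angelic 2,4,6‑trichlorobenzoic anhydride | C/C=C(/C)C(=O)OC(=O)c1c(Cl)cc(Cl)cc1Cl | intermediate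
21 | methyl 8β‑acetoxy‑3β‑angeloyloxyeudesma‑4,11(13)‑dien‑12‑oate | C=C(C(=O)OC)[C@H]1CC2=C(C)[C@@H](OC(=O)/C(C)=C\C)CC[C@]2(C)C[C@H]1OC(C)=O | intermediate
22 | methyl 8β‑acetoxy‑3β‑angeloyloxy‑5α‑hydroperoxyeudesma‑4(15),11(13)‑dien‑12‑oate | C=C(C(=O)OC)[C@H]1C[C@@]2(OO)C(=C)[C@@H](OC(=O)/C(C)=C\C)CC[C@]2(C)C[C@H]1OC(C)=O | intermediate
23 | methyl 8β‑acetoxy‑3β‑angeloyloxy‑5α‑hydroxyeudesma‑4(15),11(13)‑dien‑12‑oate | C=C(C(=O)OC)[C@H]1C[C@@]2(O)C(=C)[C@@H](OC(=O)/C(C)=C\C)CC[C@]2(C)C[C@H]1OC(C)=O | target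

## Step count
- Total steps: 13.
- Longest linear sequence: 13 (1 → 23), or 12 counted from carvone 3.

## Steps most likely to fail

**Step 6.** C7–H in 9 is doubly allylic, so the selenium ene step may take that hydrogen and give 7‑hydroxylation or a conjugated triene instead of oxidising the methyl group.
- The fallback sets out from 9 and replaces the pericyclic oxidation with an ionic one.
- HOCl made from Ca(OCl)2 and solid CO2 in CH2Cl2/H2O at 0 °C chlorinates the isopropenyl group. Proton loss from the unhindered methyl gives 12‑chloroeudesma‑4,8,11(13)‑trien‑3‑one F1.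
- N‑Methylmorpholine N‑oxide in MeCN displaces the chloride and eliminates to the aldehyde, which rejoins the route at 11.

**Step 9.** The α‑methylene lactone and the enone are radical acceptors, so hydrostannation or Giese‑type dimerisation may compete with deiodination.
- The fallback sets out from acid 12, leaves out iodine and tin altogether, and comes back at 14.
- It is a Brønsted/Lewis‑acid hydroacyloxylation: TfOH (10 mol %) in CH2Cl2 at 0 °C → rt, or AgOTf (5 mol %) in DCE at 80 °C.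
- Carboxyl‑assisted protonation at C9 closes the only geometrically possible cis γ‑lactone at C8β.
- This fallback makes no new compound (F0).

**Step 10.** Hydroxy ester 16 may relactonise faster than its hindered axial OH is acetylated.
- The fallback sets out from 14 and never lets a free γ‑hydroxy ester exist.
- After the same saponification to 15, TESOTf/2,6‑lutidine at −78 °C gives triethylsilyl 3‑oxo‑8β‑(triethylsilyloxy)eudesma‑4,11(13)‑dien‑12‑oate F2.
- Aqueous work‑up cleaves only the silyl ester, giving 3‑oxo‑8β‑(triethylsilyloxy)eudesma‑4,11(13)‑dien‑12‑oic acid F3.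
- MeI/K2CO3 in DMF gives methyl 3‑oxo‑8β‑(triethylsilyloxy)eudesma‑4,11(13)‑dien‑12‑oate F4.
- Ac2O with catalytic FeCl3 exchanges OTES directly for OAc with the C8–O bond intact, which rejoins the route at 17.

## Further compounds
F1 | step 6 | 12‑chloroeudesma‑4,8,11(13)‑trien‑3‑one | C=C(CCl)[C@H]1CC2=C(C)C(=O)CC[C@]2(C)C=C1
F0 | step 9 | none | none
F2 | step 10 | triethylsilyl 3‑oxo‑8β‑(triethylsilyloxy)eudesma‑4,11(13)‑dien‑12‑oate | C=C(C(=O)O[Si](CC)(CC)CC)[C@H]1CC2=C(C)C(=O)CC[C@]2(C)C[C@H]1O[Si](CC)(CC)CC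
F3 | step 10 | 3‑oxo‑8β‑(triethylsilyloxy)eudesma‑4,11(13)‑dien‑12‑oic acid | C=C(C(=O)O)[C@H]1CC2=C(C)C(=O)CC[C@]2(C)C[C@H]1O[Si](CC)(CC)CC
F4 | step 10 | methyl 3‑oxo‑8β‑(triethylsilyloxy)eudesma‑4,11(13)‑dien‑12‑oate | C=C(C(=O)OC)[C@H]1CC2=C(C)C(=O)CC[C@]2(C)C[C@H]1O[Si](CC)(CC)CC
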